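**Remark on the chemistry:** the target, 2-hydroxy-6-(12-phenyldodecyl)benzoic acid, has no stereocentre and is achiral, so "single enantiomer" is taken to mean the one constitution given; no stereocontrol is required.

**Retrosynthetic overview**
- The target comes from methyl 2-methoxy-6-(12-phenyldodecyl)benzoate by O-demethylation and ester hydrolysis.
- Feature: in the salicylate ring the C1(CO2H)–C6(chain) edge is the C2≡C3 unit of an alk-2-ynoate, and C2(O)–C3–C4–C5 is the C1–C4 unit of 1-methoxycyclohexa-1,3-diene. The ring is cut at C1–C2 and C5–C6 (Alder–Rickert: [4+2], then loss of ethene).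
- The ynoate comes from a terminal alkyne and methyl chloroformate; the alkyne from (12-bromododecyl)benzene and acetylide; the bromide from 12-phenyldodecan-1-ol, itself from phenyl Grignard and 12-bromododecan-1-ol.
- The diene comes from anisole by Birch reduction and base conjugation.
- Ring order: the distal phenyl ring is bought; the salicylate ring is the only ring formed, in step 7.

Key step: step 7

**Route**

Step 1
Reactants: 1 bromobenzene; 2 12-bromododecan-1-ol
Product: 6 12-phenyldodecan-1-ol, via phenylmagnesium bromide 3 (not isolated), via bromomagnesium 12-bromododecan-1-olate 4 (not isolated), via bromomagnesium 12-phenyldodecan-1-olate 5 (not isolated)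
Conditions: Mg, THF, reflux (3 equiv of Grignard); then 2, Li2CuCl4 (cat.), THF, −10 °C to rt; aq. NH4Cl
Reagents that add atoms: none
Why: Kochi-type copper-catalysed Grignard cross-coupling; the first equivalent of Grignard masks the hydroxyl as its inert magnesium alkoxide and the aryl cuprate then displaces the unhindered primary bromide.

Step 2
Reactants: 6 12-phenyldodecan-1-ol
Product: 7 (12-bromododecyl)benzene
Conditions: CBr4, PPh3, CH2Cl2, 0 °C to rt
Reagents that add atoms: carbon tetrabromide, BrC(Br)(Br)Br
Why: Appel reaction; the primary alkoxyphosphonium ion is displaced by bromide in a clean SN2 step and nothing else in the molecule reacts.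

Step 3
Reactants: 7 (12-bromododecyl)benzene
Product: 8 14-phenyltetradec-1-yne
Conditions: lithium acetylide–ethylenediamine complex, DMSO, 10 °C to rt
Reagents that add atoms: lithium acetylide–ethylenediamine complex, [Li+].[C-]#C.NCCN
Why: SN2 alkylation of an acetylide with an unbranched primary bromide in a dipolar aprotic solvent, where substitution should outrun elimination.

Step 4
Reactants: 8 14-phenyltetradec-1-yne
Product: 10 methyl 15-phenylpentadec-2-ynoate, via (14-phenyltetradec-1-yn-1-yl)lithium 9 (not isolated)
Conditions: n-BuLi, THF, −78 °C; then ClCO2Me, −78 to 0 °C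
Reagents that add atoms: methyl chloroformate, COC(=O)Cl
Why: deprotonation of the terminal alkyne and C-acylation of the lithium acetylide with a chloroformate; the benzylic and chain C–H bonds are far less acidic and are left alone.

Step 5
Reactants: 11 anisole
Product: 12 1-methoxycyclohexa-1,4-diene
Conditions: Li, NH3 (l), THF, t-BuOH, −78 to −33 °C; MeOH then H2O quench
Reagents that add atoms: none
Why: Birch reduction; the donor methoxy group directs protonation to the ortho and meta positions, so the unconjugated enol-ether diene should form.

Step 6
Reactants: 12 1-methoxycyclohexa-1,4-diene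
Product: 13 1-methoxycyclohexa-1,3-diene (expected as an equilibrium mixture enriched in 13, with residual 12, distilled and used as such)
Conditions: KOt-Bu (cat.), DMSO, rt, under Ar
Reagents that add atoms: none
Why: base-mediated prototropic isomerisation through the pentadienyl anion, which moves the isolated double bond into conjugation with the enol ether.

Step 7
Reactants: 10 methyl 15-phenylpentadec-2-ynoate; 13 1-methoxycyclohexa-1,3-diene
Product: 15 methyl 2-methoxy-6-(12-phenyldodecyl)benzoate, via racemic methyl 1-methoxy-3-(12-phenyldodecyl)bicyclo[2.2.2]octa-2,5-diene-2-carboxylate 14 (not isolated)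
Conditions: 13 (3 equiv, as the isomer mixture), neat, BHT (cat.), no base, sealed tube, 190 °C; ethene vented on cooling
Reagents that add atoms: none
Why: Alder–Rickert reaction: a concerted, suprafacial, normal-electron-demand [4+2] cycloaddition of the electron-rich diene 13 to the electron-poor ynoate 10 gives the bicyclo[2.2.2]octa-2,5-diene 14, and at the same temperature a retro-[4+2] expels the saturated C7–C8 bridge as ethene, irreversibly and with gain of aromaticity. The closest known reaction type is this very one, the thermal reaction of 1-methoxycyclohexa-1,3-dienes with alk-2-ynoates to give 6-alkyl-2-methoxybenzoates. The benzene ring is closed by an intermolecular cycloaddition that forms both new ring bonds (arene C1–C2 and C5–C6) in one event, so no Baldwin mode applies. No stereocentre survives, because the two bridgehead centres of 14 become sp2 when ethene leaves. The step needs regioselectivity, and the methoxy group secures it: the largest HOMO coefficient lies on C4 of the diene, which bonds to the β-carbon of the ynoate, so methoxy ends ortho to the ester and the chain takes the other ortho position. The saturated chain and the remote phenyl ring are inert to heat, and the excess of diene covers the unreactive 1,4-isomer carried over from step 6.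

Step 8
Reactants: 15 methyl 2-methoxy-6-(12-phenyldodecyl)benzoate
Product: 17 methyl 2-hydroxy-6-(12-phenyldodecyl)benzoate, via methyl 2-[(dibromoboranyl)oxy]-6-(12-phenyldodecyl)benzoate 16 (not isolated)
Conditions: BBr3 (1.2 equiv), CH2Cl2, −78 to 0 °C; then H2O
Reagents that add atoms: none
Why: Lewis-acid ether cleavage; boron binds the aryl ether oxygen with chelation help from the ortho ester carbonyl and bromide attacks the methyl group by SN2, while the methyl ester should survive the low temperature and limited reagent.

Step 9
Reactants: 17 methyl 2-hydroxy-6-(12-phenyldodecyl)benzoate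
Product: 19 2-hydroxy-6-(12-phenyldodecyl)benzoic acid (target), via dipotassium 2-oxido-6-(12-phenyldodecyl)benzoate 18 (not isolated)
Conditions: KOH (excess), DMSO/H2O, 90 °C, under Ar; then cold 1 M HCl to pH 2
Reagents that add atoms: potassium hydroxide, [K+].[OH-]
Why: BAc2 saponification under forcing conditions, needed because the ester is flanked by two ortho substituents and deactivated by the neighbouring phenoxide; cold acidification should release the acid without decarboxylation.

**Compound list**
1 | bromobenzene | Brc1ccccc1 | starting material
2 | 12-bromododecan-1-ol | OCCCCCCCCCCCCBr | starting material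
3 | phenylmagnesium bromide | Br[Mg]c1ccccc1 | intermediate
4 | bromomagnesium 12-bromododecan-1-olate | Br[Mg]OCCCCCCCCCCCCBr | intermediate
5 | bromomagnesium 12-phenyldodecan-1-olate | Br[Mg]OCCCCCCCCCCCCc1ccccc1 | intermediate
6 | 12-phenyldodecan-1-ol | OCCCCCCCCCCCCc1ccccc1 | intermediate
7 | (12-bromododecyl)benzene | BrCCCCCCCCCCCCc1ccccc1 | intermediate
8 | 14-phenyltetradec-1-yne | C#CCCCCCCCCCCCCc1ccccc1 | intermediate
9 | (14-phenyltetradec-1-yn-1-yl)lithium | [Li]C#CCCCCCCCCCCCCc1ccccc1 | intermediate
10 | methyl 15-phenylpentadec-2-ynoate | COC(=O)C#CCCCCCCCCCCCCc1ccccc1 | intermediate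
11 | anisole | COc1ccccc1 | starting material
12 | 1-methoxycyclohexa-1,4-diene | COC1=CCC=CC1 | intermediate
13 | 1-methoxycyclohexa-1,3-diene | COC1=CC=CCC1 | intermediate
14 | methyl 1-methoxy-3-(12-phenyldodecyl)bicyclo[2.2.2]octa-2,5-diene-2-carboxylate (racemic) | COC(=O)C1=C(CCCCCCCCCCCCc2ccccc2)C2C=CC1(OC)CC2 | intermediate
15 | methyl 2-methoxy-6-(12-phenyldodecyl)benzoate | COC(=O)c1c(OC)cccc1CCCCCCCCCCCCc1ccccc1 | intermediate
16 | methyl 2-[(dibromoboranyl)oxy]-6-(12-phenyldodecyl)benzoate | COC(=O)c1c(OB(Br)Br)cccc1CCCCCCCCCCCCc1ccccc1 | intermediate
17 | methyl 2-hydroxy-6-(12-phenyldodecyl)benzoate | COC(=O)c1c(O)cccc1CCCCCCCCCCCCc1ccccc1 | intermediate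
18 | dipotassium 2-oxido-6-(12-phenyldodecyl)benzoate | [K+].[K+].[O-]C(=O)c1c([O-])cccc1CCCCCCCCCCCCc1ccccc1 | intermediate
19 | 2-hydroxy-6-(12-phenyldodecyl)benzoic acid | O=C(O)c1c(O)cccc1CCCCCCCCCCCCc1ccccc1 | target

**Step count**
Total steps: 9. Longest linear sequence: 7 steps (1, 2, 3, 4, 7, 8, 9); the diene branch (steps 5 and 6) joins at step 7.

**Steps most likely to fail**

Step 7. The β-alkyl ynoate is a sluggish dienophile, so long heating may be needed. During that time the diene may dimerise, aromatise, or undergo a thermal [1,5]-hydrogen shift to the 2-methoxy isomer, which would erode regiochemistry; ethene extrusion may also stay incomplete. The fallback sets out from 7 and comes back at 15. Zinc insertion into 7 (Zn dust, cat. I2, DMA, 80 °C) should give (12-phenyldodecyl)zinc bromide F1. Negishi coupling of F1 with commercial methyl 2-bromo-6-methoxybenzoate (COC(=O)c1c(Br)cccc1OC; Pd(OAc)2, SPhos, THF/DMA, rt to 50 °C) should then form the aryl–alkyl bond with the ester intact and deliver 15.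

Step 1. Coupling of the aryl Grignard with the primary bromide may be slow in the presence of the aggregated magnesium alkoxide. Homocoupling to biphenyl, halogen–metal exchange, and reduction or elimination of the bromide may compete. The fallback sets out from 1 and comes back at 6. Sonogashira coupling of 1 with commercial dodec-11-yn-1-ol (OCCCCCCCCCCC#C; PdCl2(PPh3)2, CuI, Et3N, 80 °C) should give 12-phenyldodec-11-yn-1-ol F2. Hydrogenation of F2 (H2, Pd/C, EtOAc, rt) should saturate the alkyne and give 6.

Step 9. Hydroxide attack at the acyl carbon may be very slow, because the ester is di-ortho-substituted and sits next to a phenoxide. Prolonged heating and the acidic work-up invite decarboxylation of the salicylic acid. The fallback sets out from 17 and comes back at 19. Sodium ethanethiolate (excess, DMF, 100 °C; then cold dilute HCl) should cleave the ester by SN2 attack at the O-methyl carbon (alkyl–oxygen cleavage), which does not depend on access to the hindered carbonyl. No new compound is made on the way.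

Further compounds
F1 | step 7 | (12-phenyldodecyl)zinc bromide | Br[Zn]CCCCCCCCCCCCc1ccccc1
F2 | step 1 | 12-phenyldodec-11-yn-1-ol | OCCCCCCCCCCC#Cc1ccccc1
F0 | step 9 | none | none
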